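The readings are calculated with constants of no real substance, noise included.

Late in the dusk run Q stood at 16.4% after 20.0 min and 16.9% after 25.0 min, and I started from that height. Z has two ways out: with X to E and on to Q, or with a second Z to J.

| flask | Z | X | remark | time |
|---|---|---|---|---|
| dusk | 10 mM | 1.5 equiv | run made earlier |  |
| summer | 5 mM | 1.5 equiv | run made earlier |  |
| dawn | 20 mM | 1.5 equiv | run made earlier |  |
| autumn | 10 mM | 3 equiv | run made earlier |  |
| Thursday's | 10 mM (fed, over 15 min) | 1.50 equiv | all else is in the flask from the start; the feed brings no volume worth counting | 40 min |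
| Monday's | 10 mM | 1.50 equiv (fed, over 15 min) | all else is in the flask from the start; the feed brings no volume worth counting | 40 min |
| Sunday's | 10 mM | 1.50 equiv | everything together at the start | 40 min |

| run | time / min | Q / % | Z / % |
|---|---|---|---|
| dusk | 6.00 | 7.6 | 14.2 |
| dusk | 12.0 | 15.2 | 4.8 |
| dusk | 20.0 | 16.4 | 1.6 |
| dusk | 25.0 | 16.9 | 2.1 |
| summer | 2.00 | 2.0 | 52.1 |
| summer | 4.00 | 3.4 | 31.4 |
| summer | 10.0 | 11.0 | 15.8 |
| summer | 25.0 | 15.4 | 4.8 |
| dawn | 2.00 | 3.1 | 20.3 |
| dawn | 4.00 | 6.6 | 10.2 |
| dawn | 10.0 | 14.8 | 2.9 |
| dawn | 25.0 | 17.2 | 0 |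
| autumn | 6.00 | 12.8 | 9.4 |
| autumn | 12.0 | 23.6 | 2.2 |
| autumn | 20.0 | 26.6 | 0.2 |
| autumn | 25.0 | 27.8 | 0 |

(each reading ± 1 percentage point)

1. the flask that comes out highest in amount of Q, in percent of the Z charged, or "all alike" when all lie within 1.5 percentage points (Thursday's / Monday's / Sunday's / all alike)
2. Q at the end, in percent of the Z charged, Thursday's
3. Q at the end, in percent of the Z charged, Monday's
4. Q at the end, in percent of the Z charged, Sunday's

- percentages count the Z that a species holds: one J counts as two
- candidate steps: Q -> G; Z + X -> E; 2 Z -> J; E -> Q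

The first setting was the concentration. By hand, with the equivalents held, both ways go with its square, so it should change the speed and not the split. The readings agreed within their scatter: after 25.0 min the dawn run showed 17.2% of Q, and the summer run 15.4% with 4.8% of its Z still there.

The second setting was X. With x the equivalents of X and z the fraction of Z left, the two ways stand as x to Wz. Here W, my selectivity factor, is the equivalents of X that match the pull of the whole charge of Z on itself. Summed over a batch, Q comes to x/W times ln(1 + W/x), and near ten that logarithm is about 2.3. The dusk and autumn plateaus, 16.9% and 27.8%, together gave W = 22.6 equiv, so I reckoned 15.3% for Sunday's.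

The third setting was feeding Z. In dusk, 1/z grew by 1.01 min⁻¹. So in Thursday's flask Z should hold where pairing matches the feed, at z = 25.7%, and X should take 20.5% of it, more than Sunday's.

The fourth was feeding X. In Monday's flask pairing would bring Z to 6.21% by the end of the feed, so I placed it under Sunday's, without a figure.

The forecast said Thursday's, with 26%, 8.3% and 17.5% for Thursday's, Monday's and Sunday's: “Z stays low (about 25% of charge) against full X”. My two figures lay under its own.

The flasks gave 23.1%, 7.17% and 14.8%, with Thursday's highest.

    Q → G (k = 0.0159 min⁻¹)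
    Z + X → E (k = 5.62 M⁻¹ min⁻¹)
    2 Z → J (k = 39.2 M⁻¹ min⁻¹)
    E → Q (k = 0.189 min⁻¹)

In Thursday's flask Z stood at 24.8% at the end of the feed, beside my 25.7%, and Q stood at 23.1% after 40.0 min, against the 20.5% from W. The neighbour like Thursday's with 0.900 equiv of X gave 15.2%, where W gives 13.4%. In the run without the loss of 2 Z to J, Thursday's less Monday's went from 16 percentage points to −0.052 points.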